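Enabling feature: in ring B the carbons C2'(Br), C1'(O-aryl), C6'(OH) and C5'(Br) are contiguous and are followed by the unsubstituted pair C4'H–C3'H. This array is C2–C5 of a 2,5-dibromo-3,4-dioxygenated thiophene 1,1-dioxide plus one acetylene unit.
Cuts, in order: both O–CH3 bonds; C2'–C3' and C4'–C5' of ring B (retro-[4+2], SO2 and EtOH restored); the S=O and thiophene C–Br bonds; the thienyl C3–O(aryl) bond; the C1–O bond of ring A back to C1–CHO.
Forward: ring A is bought with both bromines in place and converted to a phenol, which is joined to bought 3,4-dimethoxythiophene by ether exchange. Alpha-dibromination and S-oxidation then arm the diene.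
Ring B is the only ring made. It closes in the cycloaddition with ethyl vinyl ether, loss of SO2 and EtOH makes it aromatic, and double demethylation ends the route.
Stereochemistry: the target has no stereocentre and no hindered axis, and the sp3 centres created in the key step disappear on aromatisation.

Key step: step 6

Remark on the chemistry: the target SMILES carries no stereodescriptor and the molecule is achiral (freely rotating diaryl ether), so there is only one stereoisomer to make.
Numbering used: ring A is the 3,5-dibromo-2-hydroxyphenoxy ring, with C1 bearing the ether oxygen. In ring B, C1' bears the ether oxygen, C2' Br, C3' and C4' H, C5' Br and C6' OH.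

Step 1
Reactants: 1 3,5-dibromosalicylaldehyde (3,5-dibromo-2-hydroxybenzaldehyde)
Product: 2 3,5-dibromo-2-methoxybenzaldehyde
Conditions: MeI (1.5 equiv), K2CO3 (1.5 equiv), DMF, rt → 40 °C
Reagents that add atoms: methyl iodide, CI
Why: Williamson O-methylation of the acidic salicylaldehyde phenol with carbonate base is routine and masks the ring A oxygen (C2–O) unambiguously before the second oxygen is introduced.

Step 2
Reactants: 2 3,5-dibromo-2-methoxybenzaldehyde
Product: 4 3,5-dibromo-2-methoxyphenol, via aryl formate 3 (not isolated)
Conditions: mCPBA (1.5 equiv), CH2Cl2, 40 °C; aq. NaHCO3 wash; then K2CO3 (cat.), MeOH, rt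
Reagents that add atoms: 3-chloroperbenzoic acid (mCPBA), OOC(=O)c1cccc(Cl)c1
Why: Baeyer–Villiger (Dakin-type) oxidation, in which the ortho-methoxy group favours aryl over hydride migration in the Criegee adduct, should give the labile aryl formate, which base-catalysed methanolysis cleaves to the phenol.

Step 3
Reactants: 4 3,5-dibromo-2-methoxyphenol; 5 3,4-dimethoxythiophene
Product: 6 3-(3,5-dibromo-2-methoxyphenoxy)-4-methoxythiophene
Conditions: 5 (3 equiv), p-TsOH·H2O (10 mol %), PhMe, reflux, 4 Å MS in a Soxhlet head (MeOH trap)
Reagents that add atoms: none
Why: Acid-catalysed trans-etherification of an alkoxythiophene (C2-protonation gives an oxygen-stabilised cation at C3, the phenol adds, and methanol leaves and is trapped) is standard for alcohols and known for catechol-type phenols, and the excess of 5 holds back a second exchange.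

Step 4
Reactants: 6 3-(3,5-dibromo-2-methoxyphenoxy)-4-methoxythiophene
Product: 7 2,5-dibromo-3-(3,5-dibromo-2-methoxyphenoxy)-4-methoxythiophene
Conditions: NBS (2.1 equiv), DMF, −10 → 0 °C, dark; used promptly
Reagents that add atoms: N-bromosuccinimide, O=C1CCC(=O)N1Br
Why: Electrophilic aromatic bromination with NBS should touch only the two free alpha carbons of the dioxygenated thiophene, which are far more nucleophilic than the doubly brominated ring A, as in the usual preparation of 2,5-dibromo-3,4-dialkoxythiophenes.

Step 5
Reactants: 7 2,5-dibromo-3-(3,5-dibromo-2-methoxyphenoxy)-4-methoxythiophene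
Product: 8 2,5-dibromo-3-(3,5-dibromo-2-methoxyphenoxy)-4-methoxythiophene 1,1-dioxide
Conditions: dimethyldioxirane (acetone solution, 3–4 equiv), CH2Cl2, 0 °C → rt; evaporate cold
Reagents that add atoms: dimethyldioxirane, CC1(C)OO1
Why: Oxidation of a thiophene to its 1,1-dioxide by electrophilic oxygen transfer to sulfur is known for 2,5-dihalothiophenes, and the neutral dioxirane is chosen because 7 is acid-labile, the two ring oxygens offset the deactivation by bromine, and the fully substituted sulfone should resist dimerisation.

Step 6
Reactants: 8 2,5-dibromo-3-(3,5-dibromo-2-methoxyphenoxy)-4-methoxythiophene 1,1-dioxide; 9 ethyl vinyl ether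
Product: 12 1,4-dibromo-2-(3,5-dibromo-2-methoxyphenoxy)-3-methoxybenzene (target bis-methyl ether), via bridged sulfolene adduct 10 (not isolated), via ethoxycyclohexadiene 11 (not isolated)
Conditions: 9 (20 equiv), BHT (cat.), PhMe, sealed tube, 100 °C; strip volatiles; then p-TsOH·H2O (10 mol %), PhMe, 50 °C
Reagents that add atoms: none
Why: Sulfone 8 is a non-aromatic, s-cis-locked, electron-poor diene whose bromine-bearing termini C2 and C5 add suprafacially to the C=C of 9 in an intermolecular inverse-electron-demand Diels–Alder reaction that makes C2'–C3' and C4'–C5' in one event and so closes ring B by [4+2] cycloaddition, first as the carbocycle of bridged sulfolene 10. Cheletropic extrusion of sulfur dioxide from 10 should be fast at this temperature and makes the addition irreversible, and in the resulting diene 11 the acid ionises the allylic C–OEt bond to a cyclohexadienyl cation whose charge is shared by an oxygen-bearing carbon and which loses the neighbouring proton to give arene 12. The closest known reaction type is the benzannulation of halogenated thiophene 1,1-dioxides with alkenes by Diels–Alder addition, loss of sulfur dioxide and aromatising elimination, the vinyl ether acting as an acetylene equivalent. The stereocentres of 10 and 11 are transient, so endo/exo and facial selectivity do not matter and none survives in 12, and regiochemistry does not matter either, since both orientations of 9 lead to 12 (10 and 11 are drawn for bonding of the nucleophilic CH2 terminus to the diene end next to the weaker aryloxy donor). The selectivities that count are cycloaddition ahead of self-dimerisation of 8, secured by the fully substituted diene and the large excess of 9, and loss of ethanol instead of hydrogen bromide, secured because both bromines of 11 sit on sp2 carbons and because acid triggers the elimination at low temperature before [1,5]-hydrogen shifts can place a hydrogen on a C–Br carbon.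

Step 7
Reactants: 12 1,4-dibromo-2-(3,5-dibromo-2-methoxyphenoxy)-3-methoxybenzene
Product: 14 3,6-dibromo-2-(3,5-dibromo-2-hydroxyphenoxy)phenol (CNP0181200.0), via bis(aryloxydibromoborane) 13 (not isolated)
Conditions: BBr3 (5 equiv), CH2Cl2, −78 °C → rt; then H2O, 0 °C
Reagents that add atoms: none
Why: Lewis-acid cleavage of aryl methyl ethers with boron tribromide (bromide attacks the methyl group of the O–B complex) should remove both methyl groups while the diaryl ether and the four aryl bromides stay inert, and aqueous work-up hydrolyses the B–O bonds to the free bis-phenol.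

Compound list
1 | 3,5-dibromosalicylaldehyde | O=Cc1cc(Br)cc(Br)c1O | starting material
2 | 3,5-dibromo-2-methoxybenzaldehyde | COc1c(Br)cc(Br)cc1C=O | intermediate
3 | 3,5-dibromo-2-methoxyphenyl formate (not isolated) | COc1c(Br)cc(Br)cc1OC=O | intermediate
4 | 3,5-dibromo-2-methoxyphenol | COc1c(Br)cc(Br)cc1O | intermediate
5 | 3,4-dimethoxythiophene | COc1cscc1OC | starting material
6 | 3-(3,5-dibromo-2-methoxyphenoxy)-4-methoxythiophene | COc1cscc1Oc1cc(Br)cc(Br)c1OC | intermediate
7 | 2,5-dibromo-3-(3,5-dibromo-2-methoxyphenoxy)-4-methoxythiophene | COc1c(Br)sc(Br)c1Oc1cc(Br)cc(Br)c1OC | intermediate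
8 | 2,5-dibromo-3-(3,5-dibromo-2-methoxyphenoxy)-4-methoxythiophene 1,1-dioxide | COC1=C(Br)S(=O)(=O)C(Br)=C1Oc1cc(Br)cc(Br)c1OC | intermediate
9 | ethyl vinyl ether | C=COCC | starting material
10 | 1,4-dibromo-2-(3,5-dibromo-2-methoxyphenoxy)-5-ethoxy-3-methoxy-7-thiabicyclo[2.2.1]hept-2-ene 7,7-dioxide (racemic, endo/exo mixture, one regioisomer drawn, not isolated) | CCOC1CC2(Br)C(Oc3cc(Br)cc(Br)c3OC)=C(OC)C1(Br)S2(=O)=O | intermediate
11 | 1,4-dibromo-2-(3,5-dibromo-2-methoxyphenoxy)-5-ethoxy-3-methoxycyclohexa-1,3-diene (racemic, one regioisomer drawn, not isolated) | CCOC1CC(Br)=C(Oc2cc(Br)cc(Br)c2OC)C(OC)=C1Br | intermediate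
12 | 1,4-dibromo-2-(3,5-dibromo-2-methoxyphenoxy)-3-methoxybenzene | COc1c(Br)cc(Br)cc1Oc1c(Br)ccc(Br)c1OC | intermediate
13 | bis(dibromoboryl) derivative of the target, both phenolic oxygens as O–BBr2 (not isolated) | BrB(Br)Oc1c(Br)cc(Br)cc1Oc1c(Br)ccc(Br)c1OB(Br)Br | intermediate
14 | 3,6-dibromo-2-(3,5-dibromo-2-hydroxyphenoxy)phenol, achiral | Oc1c(Br)cc(Br)cc1Oc1c(Br)ccc(Br)c1O | target

Total step count: 7. Longest linear sequence: 7 steps (1 → 14); 5 and 9 are bought and enter directly.

Steps most likely to fail

Step 3. The exchange may be slow or incomplete, because the brominated phenol is a weak nucleophile and leaves the mixed ketal more readily than methanol, so acid-induced oligomerisation of the thiophene could take over. The fallback forms the same C–O bond by oxidative copper coupling instead of ionic exchange.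
- It sets out from phenol 4.
- Purchased 3-bromo-4-methoxythiophene F1 is converted by bromine–lithium exchange (n-BuLi, Et2O, −78 °C), quenching with triisopropyl borate and mild acidic hydrolysis into (4-methoxythiophen-3-yl)boronic acid F2.
- A Chan–Lam coupling of F2 with 4 follows (Cu(OAc)2, pyridine, 4 Å MS, CH2Cl2, air, rt). Aryl bromides are inert under these conditions, and the coupling comes back to the route at 6.

Step 5. The first oxygen transfer to the bromine-deactivated sulfur may be sluggish, so oxidation at ring carbon or decay of the labile dibromide could compete. The fallback inverts the order of bromination and oxidation.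
- It sets out from 6, whose bromine-free and more electron-rich thiophene should accept oxygen more readily.
- Dimethyldioxirane at −20 to 0 °C should give 3-(3,5-dibromo-2-methoxyphenoxy)-4-methoxythiophene 1,1-dioxide F3, which is kept cold and dilute and used at once.
- The two alpha carbons of F3 are the nucleophilic ends of beta-oxygenated vinyl sulfones. NBS (2 equiv, MeCN) brominates them by bromonium transfer and proton loss, which comes back to the route at 8.

Step 6. The donor-substituted diene may react too slowly with an electron-rich alkene. The higher temperatures then needed would invite hydrogen shifts at the diene stage followed by loss of hydrogen bromide, and acid formed from the extruded gas could polymerise the vinyl ether. The fallback keeps the same two bonds but uses a strained, electronically neutral acetylene equivalent and aromatises by cycloreversion instead of elimination.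
- It sets out from 8, which is heated with norbornadiene F4 (excess, xylene, 110 → 140 °C).
- This should give the bridged sulfone adduct F5, which loses sulfur dioxide to the tricyclic diene F6.
- Retro-Diels–Alder expulsion of cyclopentadiene from F6 comes back to the route at 12.

Further compounds
F1 | step 3 | 3-bromo-4-methoxythiophene (purchased) | COc1cscc1Br
F2 | step 3 | (4-methoxythiophen-3-yl)boronic acid | COc1cscc1B(O)O
F3 | step 5 | 3-(3,5-dibromo-2-methoxyphenoxy)-4-methoxythiophene 1,1-dioxide | COC1=CS(=O)(=O)C=C1Oc1cc(Br)cc(Br)c1OC
F4 | step 6 | norbornadiene, bicyclo[2.2.1]hepta-2,5-diene (purchased) | C1C2C=CC1C=C2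
F5 | step 6 | 5,8-dibromo-6-(3,5-dibromo-2-methoxyphenoxy)-7-methoxy-1,4,4a,5,8,8a-hexahydro-1,4-methano-5,8-epithionaphthalene S,S-dioxide (racemic, relative configuration left open) | COC1=C(Oc2cc(Br)cc(Br)c2OC)C2(Br)C3C4C=CC(C4)C3C1(Br)S2(=O)=O
F6 | step 6 | 5,8-dibromo-6-(3,5-dibromo-2-methoxyphenoxy)-7-methoxy-1,4,4a,8a-tetrahydro-1,4-methanonaphthalene (racemic, relative configuration left open) | COC1=C(Br)C2C3C=CC(C3)C2C(Br)=C1Oc1cc(Br)cc(Br)c1OC
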